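**Plan**
- Numbering: lactone ring O1, C2(=O), C3=C4, C5, C6; side chain C1'–C15' (OH on C2', C4', C6'; C7'–C15' is the nonyl group).
- Retrosynthetic cuts, in order: (a) lactone O1–C2 and C3=C4, giving a Z-enoate from a C4 aldehyde; (b) C6'–C7' and C4'–C5' in one operation, giving nonyl on boron, a vinyl group (C6'=C5') and a C4' acyl chloride; (c) C2'–C3' and C6–C5, giving propane-1,3-diol (C2', C1', C6) and two allyl units.
- Enabling feature: C6'(OH)–C5'H2–C4'(OH) is a β-hydroxy-ketone-level triad whose carbinol carbon C6' carries only an unbranched primary alkyl chain. Nonyl can therefore migrate from boron to C6' of a B-vinyl ate complex while C5' is acylated by C4'. The anti C2'–O/C6–O1 pair is C2-symmetric, so one diol serves both ends.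
- Forward order: core C2'–C1'–C6 with both allyl arms (step 1); one arm cut back to the C4' acyl chloride (steps 2–5); C7'–C15', C6' and C5' added together (step 6); C4' carbinol (step 7); second arm converted to C4–C3–C2 and the lactone ring, the only ring of the target, closed last (steps 9–11).
- Stereochemistry: C2' and C6 from the catalyst made from [Ir(cod)Cl]2 and (S)-Cl,MeO-BIPHEP (step 1); C6' from the catalyst made from NiBr2·DME and the chiral diamine (step 6); C4' from C6' by 1,3-syn reduction (step 7); the Z-alkene from step 10.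

Key step: step 6

Assumption: the facial sense of the catalyst-controlled step 1 is assigned by analogy with related substrates; the ligand enantiomer named is the one expected to give the configuration drawn, and its antipode would be used if a model reaction shows the opposite sense. For step 6, a model reaction settles the choice of diamine enantiomer.

**Step 1**
Reactants: 1 propane-1,3-diol; 2 allyl acetate (two equivalents are consumed, one per carbinol)
Product: 3 (4S,6S)-nona-1,8-diene-4,6-diol
Conditions: [Ir(cod)Cl]2 (cat.), (S)-Cl,MeO-BIPHEP (cat.), 4-chloro-3-nitrobenzoic acid (cat.), Cs2CO3 (cat.), 2 (excess), 1,4-dioxane, 90 °C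
Reagents that add atoms: allyl acetate (second equivalent), CC(=O)OCC=C
Why: Two-directional iridium-catalysed transfer-hydrogenative carbonyl allylation (Krische allylation), in which each primary alcohol in turn is dehydrogenated to the aldehyde and allylated under control of the catalyst formed from [Ir(cod)Cl]2, (S)-Cl,MeO-BIPHEP and the nitrobenzoic acid, so that one molecule of 2 is consumed at each end, both carbinol centres (future C2' and C6) are set by the catalyst and the second addition enriches the C2-symmetric anti diol.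

**Step 2**
Reactants: 3 (4S,6S)-nona-1,8-diene-4,6-diol
Product: 4 (4S,6S)-2,2-dimethyl-4,6-di(prop-2-en-1-yl)-1,3-dioxane
Conditions: 2,2-dimethoxypropane, PPTS (cat.), CH2Cl2, rt
Reagents that add atoms: 2,2-dimethoxypropane, COC(C)(C)OC
Why: Acid-catalysed transacetalisation ties the anti 1,3-diol into a trans-4,6-disubstituted dioxane that should survive the oxidants, the acyl chloride stage and the organoboron chemistry, with no stereocentre touched.

**Step 3**
Reactants: 4 (4S,6S)-2,2-dimethyl-4,6-di(prop-2-en-1-yl)-1,3-dioxane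
Product: 6 2-[(4R,6S)-2,2-dimethyl-6-(prop-2-en-1-yl)-1,3-dioxan-4-yl]acetaldehyde, via mono-diol 5 (not isolated)
Conditions: OsO4 (cat.), NaIO4 (2 equiv), 2,6-lutidine, 1,4-dioxane/H2O 3:1, rt; stopped at partial conversion, recovered 4 recycled
Reagents that add atoms: sodium periodate, [Na+].[O-][I](=O)(=O)=O (oxygen relayed through catalytic osmium tetroxide, O=[Os](=O)(=O)=O)
Why: Lemieux–Johnson cleavage limited to one alkene by the amount of periodate is statistical, but the two allyl groups are homotopic (C2 axis), so every mono-cleavage should give the same aldehyde, and unreacted 4 and the dialdehyde are separable by polarity.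

**Step 4**
Reactants: 6 2-[(4R,6S)-2,2-dimethyl-6-(prop-2-en-1-yl)-1,3-dioxan-4-yl]acetaldehyde
Product: 7 2-[(4R,6S)-2,2-dimethyl-6-(prop-2-en-1-yl)-1,3-dioxan-4-yl]acetic acid
Conditions: NaClO2, NaH2PO4, 2-methylbut-2-ene, t-BuOH/H2O, 0 °C to rt
Reagents that add atoms: sodium chlorite, [Na+].[O-]Cl=O
Why: Pinnick oxidation converts the aldehyde to the acid at buffered pH, with 2-methylbut-2-ene trapping hypochlorous acid so that the remaining alkene and the acetonide should stay intact.

**Step 5**
Reactants: 7 2-[(4R,6S)-2,2-dimethyl-6-(prop-2-en-1-yl)-1,3-dioxan-4-yl]acetic acid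
Product: 8 2-[(4R,6S)-2,2-dimethyl-6-(prop-2-en-1-yl)-1,3-dioxan-4-yl]acetyl chloride
Conditions: 1-chloro-N,N,2-trimethylprop-1-en-1-amine (Ghosez reagent), CH2Cl2, 0 °C to rt; concentrated and used crude
Reagents that add atoms: 1-chloro-N,N,2-trimethylprop-1-en-1-amine, CC(C)=C(Cl)N(C)C
Why: The chloroenamine converts the acid to the acyl chloride under neutral conditions with only an inert amide as by-product, so no HCl is released that could open the acetonide.

**Step 6**
Reactants: 9 non-1-ene; 10 tetravinylstannane; 8 2-[(4R,6S)-2,2-dimethyl-6-(prop-2-en-1-yl)-1,3-dioxan-4-yl]acetyl chloride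
Product: 15 (4R)-1-[(4R,6S)-2,2-dimethyl-6-(prop-2-en-1-yl)-1,3-dioxan-4-yl]-4-hydroxytridecan-2-one, via 9-nonyl-9-BBN 11 (not isolated), via vinyllithium 12 (not isolated), via lithium vinyl borate 13 (not isolated), via β-boryl ketone 14 (not isolated)
Conditions: 9, 9-BBN-H, THF, rt; 12 (from 10 and n-BuLi, Et2O, halide-free), 0 °C to rt; NiBr2·DME (cat.), C2-symmetric N,N'-dimethyl-1,2-diphenylethane-1,2-diamine (cat., used as whichever enantiomer delivers 14), 8, THF, 0 °C to rt; then pH 7 phosphate buffer, 30% aq. H2O2, 0 °C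
Reagents that add atoms: hydrogen peroxide, OO
Why: Proposed new method: hydroboration puts boron on C7' of 9 and vinyllithium 12 turns borane 11 into the four-coordinate borate 13; acyl chloride 8 adds oxidatively to zerovalent nickel, the resulting divalent acyl nickel species binds the vinyl group of 13 and induces a 1,2-metalate shift in which C7' migrates from boron to the boron-bearing vinyl carbon C6' anti to the metal, and reductive elimination then joins C5' to the acyl carbon C4'. The closest known reaction types are the nickel-catalysed conjunctive coupling of 9-BBN-derived vinyl borates with acyl chlorides, which gives β-boryl ketones without enantiocontrol, and the nickel/chiral diamine-catalysed enantioselective conjunctive coupling of the same borates with aryl halides; the proposal merges the two, so that the diamine controls the acyl manifold, and ends with the known stereoretentive oxidation of the secondary C–B bond. No ring is closed in this step. The new C6' stereocentre is set by the chiral diamine on nickel, which selects the vinyl face that is bound while the nonyl group arrives on the opposite face, and it is carried through the oxidation with retention; the two dioxane stereocentres of 8 are remote and untouched. The step needs migration of the primary nonyl ligand instead of a bicyclic B–C bond, which the 9-BBN cage secures because its boron-bound bridgehead carbons are poor migrating groups, and it needs the metalate shift to outrun direct transfer of a boron ligand to the acyl nickel species, which the diamine-ligated nickel centre and the electron-rich borate alkene should secure while the unactivated allyl group of 8 stays out of play. Buffered peroxide keeps the β-hydroxy ketone away from base, so that neither retro-aldol cleavage nor β-elimination of the acetal oxygen at C2' intervenes.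

**Step 7**
Reactants: 15 (4R)-1-[(4R,6S)-2,2-dimethyl-6-(prop-2-en-1-yl)-1,3-dioxan-4-yl]-4-hydroxytridecan-2-one
Product: 17 (2R,4R)-1-[(4S,6S)-2,2-dimethyl-6-(prop-2-en-1-yl)-1,3-dioxan-4-yl]tridecane-2,4-diol, via boron chelate 16 (not isolated)
Conditions: Et2BOMe, THF/MeOH 4:1, −78 °C; NaBH4, −78 °C; AcOH, then MeOH co-evaporation
Reagents that add atoms: none
Why: Narasaka–Prasad reduction, in which diethylboron locks the C6' oxygen and the C4' ketone in a six-membered chelate 16 and borohydride attacks axially, should give the 1,3-syn diol (new C4' centre controlled by C6'), the boron being removed by methanolysis.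

**Step 8**
Reactants: 17 (2R,4R)-1-[(4S,6S)-2,2-dimethyl-6-(prop-2-en-1-yl)-1,3-dioxan-4-yl]tridecane-2,4-diol
Product: 18 (4R,6R)-4-{[(4R,6S)-2,2-dimethyl-6-(prop-2-en-1-yl)-1,3-dioxan-4-yl]methyl}-2,2-dimethyl-6-nonyl-1,3-dioxane
Conditions: 2,2-dimethoxypropane (excess), PPTS (cat.), CH2Cl2, rt
Reagents that add atoms: 2,2-dimethoxypropane, COC(C)(C)OC
Why: Acetonide formation on the syn 1,3-diol gives the chair cis-4,6-disubstituted dioxane and masks both hydroxyls for the basic olefination, the excess ketal keeping the existing trans-acetonide in place.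

**Step 9**
Reactants: 18 (4R,6R)-4-{[(4R,6S)-2,2-dimethyl-6-(prop-2-en-1-yl)-1,3-dioxan-4-yl]methyl}-2,2-dimethyl-6-nonyl-1,3-dioxane
Product: 20 2-[(4R,6S)-6-{[(4R,6R)-2,2-dimethyl-6-nonyl-1,3-dioxan-4-yl]methyl}-2,2-dimethyl-1,3-dioxan-4-yl]acetaldehyde, via diol 19 (not isolated)
Conditions: OsO4 (cat.), NaIO4, 2,6-lutidine, 1,4-dioxane/H2O 3:1, rt
Reagents that add atoms: sodium periodate, [Na+].[O-][I](=O)(=O)=O (oxygen relayed through catalytic osmium tetroxide, O=[Os](=O)(=O)=O)
Why: Lemieux–Johnson cleavage of the only remaining alkene unmasks C4 of the future lactone as a β-alkoxy aldehyde, the lutidine buffer protecting both acetonides and suppressing β-elimination.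

**Step 10**
Reactants: 20 2-[(4R,6S)-6-{[(4R,6R)-2,2-dimethyl-6-nonyl-1,3-dioxan-4-yl]methyl}-2,2-dimethyl-1,3-dioxan-4-yl]acetaldehyde
Product: 21 methyl (2Z)-4-[(4S,6R)-6-{[(4R,6R)-2,2-dimethyl-6-nonyl-1,3-dioxan-4-yl]methyl}-2,2-dimethyl-1,3-dioxan-4-yl]but-2-enoate
Conditions: (CF3CH2O)2P(O)CH2CO2Me, KN(SiMe3)2, 18-crown-6, THF, −78 °C
Reagents that add atoms: methyl bis(2,2,2-trifluoroethyl)phosphonoacetate, COC(=O)CP(=O)(OCC(F)(F)F)OCC(F)(F)F
Why: Still–Gennari olefination with the electron-poor phosphonate under dissociating conditions collapses kinetically and should give the (Z)-enoate needed for ring closure, the low temperature guarding against β-elimination of the acetal oxygen.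

**Step 11**
Reactants: 21 methyl (2Z)-4-[(4S,6R)-6-{[(4R,6R)-2,2-dimethyl-6-nonyl-1,3-dioxan-4-yl]methyl}-2,2-dimethyl-1,3-dioxan-4-yl]but-2-enoate
Product: 23 (6S)-6-[(2S,4R,6R)-2,4,6-trihydroxypentadecyl]-5,6-dihydro-2H-pyran-2-one, via tetrahydroxy Z-ester 22 (not isolated)
Conditions: 2 M aq. HCl, THF, 0 °C to rt
Reagents that add atoms: none
Why: Acid hydrolysis removes both acetonides and the freed C6 hydroxyl, held next to the ester by the Z double bond, should lactonise to the six-membered 5,6-dihydropyran-2-one (the other hydroxyls could only give eight-, ten- or twelve-membered rings), with no stereocentre touched.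

**Compound list**
1 | propane-1,3-diol | OCCCO | starting material
2 | allyl acetate (prop-2-en-1-yl acetate) | CC(=O)OCC=C | starting material
3 | (4S,6S)-nona-1,8-diene-4,6-diol | C=CC[C@H](O)C[C@@H](O)CC=C | intermediate
4 | (4S,6S)-2,2-dimethyl-4,6-di(prop-2-en-1-yl)-1,3-dioxane | C=CC[C@H]1C[C@H](CC=C)OC(C)(C)O1 | intermediate
5 | mono-diol: 4 with one CH=CH2 turned into CH(OH)CH2OH, ring centres as in 4, both epimers at the new carbinol | OCC(O)C[C@H]1C[C@H](CC=C)OC(C)(C)O1 | intermediate
6 | 2-[(4R,6S)-2,2-dimethyl-6-(prop-2-en-1-yl)-1,3-dioxan-4-yl]acetaldehyde | O=CC[C@H]1C[C@H](CC=C)OC(C)(C)O1 | intermediate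
7 | 2-[(4R,6S)-2,2-dimethyl-6-(prop-2-en-1-yl)-1,3-dioxan-4-yl]acetic acid | OC(=O)C[C@H]1C[C@H](CC=C)OC(C)(C)O1 | intermediate
8 | 2-[(4R,6S)-2,2-dimethyl-6-(prop-2-en-1-yl)-1,3-dioxan-4-yl]acetyl chloride | ClC(=O)C[C@H]1C[C@H](CC=C)OC(C)(C)O1 | intermediate
9 | non-1-ene | CCCCCCCC=C | starting material
10 | tetravinylstannane | C=C[Sn](C=C)(C=C)C=C | starting material
11 | 9-nonyl-9-borabicyclo[3.3.1]nonane | CCCCCCCCCB1C2CCCC1CCC2 | intermediate
12 | vinyllithium | [Li]C=C | intermediate
13 | lithium 9-ethenyl-9-nonyl-9-boranuidabicyclo[3.3.1]nonane | [Li+].CCCCCCCCC[B-]1(C=C)C2CCCC1CCC2 | intermediate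
14 | (4R)-4-(9-borabicyclo[3.3.1]nonan-9-yl)-1-[(4R,6S)-2,2-dimethyl-6-(prop-2-en-1-yl)-1,3-dioxan-4-yl]tridecan-2-one | CCCCCCCCC[C@@H](B1C2CCCC1CCC2)CC(=O)C[C@H]1C[C@H](CC=C)OC(C)(C)O1 | intermediate
15 | (4R)-1-[(4R,6S)-2,2-dimethyl-6-(prop-2-en-1-yl)-1,3-dioxan-4-yl]-4-hydroxytridecan-2-one | CCCCCCCCC[C@@H](O)CC(=O)C[C@H]1C[C@H](CC=C)OC(C)(C)O1 | intermediate
16 | (4R)-1-[(4R,6S)-2,2-dimethyl-6-(prop-2-en-1-yl)-1,3-dioxan-4-yl]-2-oxotridecan-4-yl diethylborinate (ketone oxygen coordinated to boron) | CCCCCCCCC[C@@H](OB(CC)CC)CC(=O)C[C@H]1C[C@H](CC=C)OC(C)(C)O1 | intermediate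
17 | (2R,4R)-1-[(4S,6S)-2,2-dimethyl-6-(prop-2-en-1-yl)-1,3-dioxan-4-yl]tridecane-2,4-diol | CCCCCCCCC[C@@H](O)C[C@@H](O)C[C@H]1C[C@H](CC=C)OC(C)(C)O1 | intermediate
18 | (4R,6R)-4-{[(4R,6S)-2,2-dimethyl-6-(prop-2-en-1-yl)-1,3-dioxan-4-yl]methyl}-2,2-dimethyl-6-nonyl-1,3-dioxane | CCCCCCCCC[C@@H]1C[C@H](C[C@H]2C[C@H](CC=C)OC(C)(C)O2)OC(C)(C)O1 | intermediate
19 | diol: 18 with CH=CH2 turned into CH(OH)CH2OH, ring centres as in 18, both epimers at the new carbinol | CCCCCCCCC[C@@H]1C[C@H](C[C@H]2C[C@H](CC(O)CO)OC(C)(C)O2)OC(C)(C)O1 | intermediate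
20 | 2-[(4R,6S)-6-{[(4R,6R)-2,2-dimethyl-6-nonyl-1,3-dioxan-4-yl]methyl}-2,2-dimethyl-1,3-dioxan-4-yl]acetaldehyde | CCCCCCCCC[C@@H]1C[C@H](C[C@H]2C[C@H](CC=O)OC(C)(C)O2)OC(C)(C)O1 | intermediate
21 | methyl (2Z)-4-[(4S,6R)-6-{[(4R,6R)-2,2-dimethyl-6-nonyl-1,3-dioxan-4-yl]methyl}-2,2-dimethyl-1,3-dioxan-4-yl]but-2-enoate | CCCCCCCCC[C@@H]1C[C@H](C[C@H]2C[C@H](C/C=C\C(=O)OC)OC(C)(C)O2)OC(C)(C)O1 | intermediate
22 | methyl (2Z,5S,7R,9R,11R)-5,7,9,11-tetrahydroxyicos-2-enoate | CCCCCCCCC[C@@H](O)C[C@@H](O)C[C@H](O)C[C@@H](O)C/C=C\C(=O)OC | intermediate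
23 | (6S)-6-[(2S,4R,6R)-2,4,6-trihydroxypentadecyl]-5,6-dihydro-2H-pyran-2-one | CCCCCCCCC[C@@H](O)C[C@@H](O)C[C@H](O)C[C@@H]1CC=CC(=O)O1 | target

**Totals**
Total steps: 11. Longest linear sequence: 11 steps (1 to 23); non-1-ene and tetravinylstannane enter as purchased materials in step 6.

**Steps most likely to fail**

1. Step 6 (key step, proposed new method). Risks: direct transfer of a boron ligand to the acyl nickel species or uncatalysed attack of the borate on the acyl chloride may outrun the metalate shift; facial selectivity may be poor with this β-oxygenated acyl chloride; the product may be lost by retro-aldol cleavage during oxidation. The fallback sets out from aldehyde 6 and returns at diol 17, still forming the C6'–C7' bond but by acyl substitution, and uses known chemistry only. A Mukaiyama acetate aldol of 6 with 1-methoxy-1-(trimethylsilyloxy)ethene, catalysed by a chiral titanium Schiff-base complex (Ti(OiPr)4, binaphthyl-derived tridentate ligand, 3,5-di-tert-butylsalicylic acid), should give the trimethylsilyl ether F1 with C4' set by the catalyst. Bu4NF in the work-up frees the hydroxy ester F2. MeNH(OMe)·HCl with i-PrMgCl converts it to the Weinreb amide F3. Excess C9H19MgBr then adds once to give the β-hydroxy ketone F4 (hydroxyl on C4', ketone on C6'). The conditions of step 7 reduce F4 1,3-syn, now setting C6' from C4', to give 17.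

2. Step 11. Risks: under the acid needed for the cis-acetonide, the freed C2' hydroxyl may add in conjugate fashion to C4 of the enoate or lactone, or the Z-alkene may isomerise before ring closure. The fallback sets out from 21 and returns at 23, generating the Michael acceptor only after all hydroxyls are free. i-Bu2AlH (CH2Cl2, −78 °C) reduces the ester to the (Z)-allylic alcohol F5. Aqueous acid then removes both acetonides to give the pentaol F6. TEMPO (cat.) with PhI(OAc)2 oxidises only the primary allylic hydroxyl; the enal closes onto the C6 hydroxyl as the lactol F7, which is oxidised on to lactone 23.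

3. Step 10. Risks: erosion of Z-selectivity, or β-elimination of the acetal oxygen from the β-alkoxy aldehyde under the basic conditions. The fallback sets out from aldehyde 20 and returns at 21, fixing the geometry by syn hydrogenation instead of by olefination. Ohira–Bestmann homologation (dimethyl (1-diazo-2-oxopropyl)phosphonate, K2CO3, MeOH) gives the terminal alkyne F8. n-BuLi followed by methyl chloroformate gives the ynoate F9. Semi-hydrogenation over Pd/CaCO3 poisoned with Pb(OAc)2 (Lindlar catalyst) with quinoline gives 21.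

**Further compounds**
F1 | step 6 | methyl (3S)-4-[(4R,6S)-2,2-dimethyl-6-(prop-2-en-1-yl)-1,3-dioxan-4-yl]-3-[(trimethylsilyl)oxy]butanoate | COC(=O)C[C@@H](O[Si](C)(C)C)C[C@H]1C[C@H](CC=C)OC(C)(C)O1
F2 | step 6 | methyl (3S)-4-[(4S,6S)-2,2-dimethyl-6-(prop-2-en-1-yl)-1,3-dioxan-4-yl]-3-hydroxybutanoate | COC(=O)C[C@@H](O)C[C@H]1C[C@H](CC=C)OC(C)(C)O1
F3 | step 6 | (3S)-4-[(4S,6S)-2,2-dimethyl-6-(prop-2-en-1-yl)-1,3-dioxan-4-yl]-3-hydroxy-N-methoxy-N-methylbutanamide | CON(C)C(=O)C[C@@H](O)C[C@H]1C[C@H](CC=C)OC(C)(C)O1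
F4 | step 6 | (2S)-1-[(4S,6S)-2,2-dimethyl-6-(prop-2-en-1-yl)-1,3-dioxan-4-yl]-2-hydroxytridecan-4-one | CCCCCCCCCC(=O)C[C@@H](O)C[C@H]1C[C@H](CC=C)OC(C)(C)O1
F5 | step 11 | (2Z)-4-[(4S,6R)-6-{[(4R,6R)-2,2-dimethyl-6-nonyl-1,3-dioxan-4-yl]methyl}-2,2-dimethyl-1,3-dioxan-4-yl]but-2-en-1-ol | CCCCCCCCC[C@@H]1C[C@H](C[C@H]2C[C@H](C/C=C\CO)OC(C)(C)O2)OC(C)(C)O1
F6 | step 11 | (2Z,5S,7R,9R,11R)-icos-2-ene-1,5,7,9,11-pentol | CCCCCCCCC[C@@H](O)C[C@@H](O)C[C@H](O)C[C@@H](O)C/C=C\CO
F7 | step 11 | (6S)-6-[(2S,4R,6R)-2,4,6-trihydroxypentadecyl]-5,6-dihydro-2H-pyran-2-ol (both anomers) | CCCCCCCCC[C@@H](O)C[C@@H](O)C[C@H](O)C[C@@H]1CC=CC(O)O1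
F8 | step 10 | (4R,6R)-4-{[(4R,6S)-2,2-dimethyl-6-(prop-2-yn-1-yl)-1,3-dioxan-4-yl]methyl}-2,2-dimethyl-6-nonyl-1,3-dioxane | CCCCCCCCC[C@@H]1C[C@H](C[C@H]2C[C@H](CC#C)OC(C)(C)O2)OC(C)(C)O1
F9 | step 10 | methyl 4-[(4S,6R)-6-{[(4R,6R)-2,2-dimethyl-6-nonyl-1,3-dioxan-4-yl]methyl}-2,2-dimethyl-1,3-dioxan-4-yl]but-2-ynoate | CCCCCCCCC[C@@H]1C[C@H](C[C@H]2C[C@H](CC#CC(=O)OC)OC(C)(C)O2)OC(C)(C)O1
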